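The 69% of starting complex left in the south run at 50.0 min and the 68% left in the north-east run at the same time hardly differ, although north-east was charged 1.50 times the incoming ligand.

in all of them: starting complex 0.050 M
- south: incoming ligand 0.050 M; run made earlier
- north-east: incoming ligand 0.075 M; run made earlier
- delta: incoming ligand 0.100 M; time 50 min
- eta: incoming ligand 0.100 M; time 80 min

| run | time / min | starting complex / % | complex with one exchanged / % | complex with two exchanged / % | complex with three exchanged / % |
|---|---|---|---|---|---|
| south | 6.00 | 95 | 6 | 0 | 0 |
| south | 20.0 | 86 | 14 | 4 | 4 |
| south | 30.0 | 80 | 18 | 0 | 1 |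
| south | 50.0 | 69 | 21 | 2 | 2 |
| north-east | 6.00 | 94 | 9 | 3 | 0 |
| north-east | 20.0 | 79 | 19 | 2 | 0 |
| north-east | 30.0 | 71 | 25 | 7 | 5 |
| north-east | 50.0 | 68 | 25 | 7 | 7 |

(scatter of a reading: 2 percentage points)

- which of these there is most of at the end, counted by the starting complex in it, delta (starting complex / complex with three exchanged / complex with two exchanged / complex with one exchanged)
- which of these there is most of at the end, counted by the starting complex in it, eta (starting complex / complex with three exchanged / complex with two exchanged / complex with one exchanged)
- the largest of these amounts at the end, in percent of the starting complex charged, delta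
- the largest of these amounts at the end, in percent of the starting complex charged, eta



Earlier the two runs kept one clock: south at 30.0 min shows 80% and north-east at 20.0 min shows 79%, with the same product c(incoming ligand)·t. While ligand lasts, the starting complex decays pseudo-first-order at a rate proportional to c(incoming ligand), so the logarithm of its leftover measures the time integral of that concentration. I therefore ask how that integral ends. A ligand lost at second order in itself falls as its charge over (1 + x), with x proportional to c·t, and the integral grows only as ln(1 + x). The runs give no reading of the ligand, so as a working choice, not a value read off them, I set x = 1 at north-east's last reading. South then ends at x = 0.667. The reach B, the logarithm of the leftover gained per unit of ln(1 + x), is then 0.556. My reckoning is: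

left = 1 / (1 + x)^B

delta: x = 1.33, left = 62.4%

eta: x = 2.13, left = 53.0%

The same curve gives 75.3% for south's last reading of 69%, so that gap is my margin, wider than the scatter.

The forecast differs from my reckoning: it names starting complex in delta and starting complex in eta, at 67% and 67%, holding that “the reaction seems to stall near 30% conversion”.

The flask gives starting complex at 59.7% in delta and starting complex at 54.5% in eta, beside my 62.4% and 53.0%; delta still falls from 70.0% at 25.0 min to 59.7% at 50.0 min.

    complex with two exchanged + incoming ligand ⇌ leaving ligand + complex with three exchanged (K = 13.0, k = 0.0150 M⁻¹ s⁻¹)
    complex with one exchanged + incoming ligand ⇌ leaving ligand + complex with two exchanged (K = 8.60, k = 0.00580 M⁻¹ s⁻¹)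
    starting complex + incoming ligand ⇌ leaving ligand + complex with one exchanged (K = 0.900, k = 0.00370 M⁻¹ s⁻¹)
    2 incoming ligand → homo dimer (k = 0.00260 M⁻¹ s⁻¹)
    crystals ⇌ leaving ligand, rate k5*(cs5 - [leaving ligand]) while solid is left; crystals form when [leaving ligand] > cs5 (solubility = 9.10 mM, k = 0.0560 s⁻¹)
    incoming ligand → decomposition product (k = 8.00 × 10⁻⁷ s⁻¹)

In eta the homo dimer uses incoming ligand 2.8 times as fast as the forward first exchange at the start, and still 1.6 times as fast at 31.5 min. Less of the ligand's charge than of the starting complex's remains at the end of eta, 14% against 54%.

For the neighbour of eta charged with 0.40 M of incoming ligand, x = 8.53 and the reach B gives 28.5% of starting complex left. The computed flask holds 27.8%.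

The earlier runs and the new flask stem from a simulated flask from invented constants; noise was put on by code.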